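## Analysis of the target

Atom labels used throughout: C1 is the benzylic carbinol carbon (it carries ring A, a 3,4-dimethoxyphenyl ring), C2 the branching methine, C3 the acylated CH2–O carbon. The side chain on C2 is C1' (allylic CH2), C2'=C3' (alkene), with ring B (the second 3,4-dimethoxyphenyl ring) on C3'. The acyl group is C1'' (C=O), C2''=C3'', C4'' (CH3), with a CH2OH on C2''.

The target is an acyclic 1-aryl-2-cinnamylpropane-1,3-diol whose primary oxygen O3 carries a (Z)-2-(hydroxymethyl)but-2-enoyl group; its only rings are the two identical arene rings A and B. It has two contiguous stereocentres, C1 (S) and C2 (R). They are syn in the aldol sense: with C3–C2–C1–ring A drawn zigzag, the OH on C1 and C1' on C2 lie on the same side. There are two alkene geometries: E at C2'=C3', and Z at C2''=C3'', where the methyl C4'' is cis to the ester carbonyl (the less stable, angelate-type arrangement). The sensitive groups are the electron-rich benzylic alcohol at C1 (ionises in acid), the 1,3-diol monoester (O3→O1 acyl shift in base), and the Z-acrylate, which can isomerise to E by reversible conjugate addition once its carboxyl is activated. The difficulty is economy, not size: C2 is bonded to three different carbon arms, three hydroxyl groups must be told apart, and the acid geometry must not be lost.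

The feature the route exploits is the triad C3–C2–C1'. It is an acrylate in disguise: C3 is a carboxyl-level carbon, C2 its α-carbon, C1' its β-carbon. C1' is bonded to the sp2 carbon C2' of an (E)-styrene (a hydrometalated aryl alkyne carrying ring B). C2 is bonded to the carbinol C1 (the carbonyl carbon of an aryl aldehyde carrying ring A). C2 can therefore be the hub of a three-component conjugate addition/aldol union.

## Retrosynthetic reasoning

**16 ⇒ 15.** The last disconnection is the O–Si bond of a silyl ether on the C2'' hydroxymethyl group. The mask is needed only while the ester is made, so that this hydroxyl cannot be acylated or close a four-membered lactone.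

**15 ⇒ 10 + 14 (plus one carbonyl carbon from the gas phase).** Both bonds at C1'' are cut: C1''–O3 and C1''–C2''. This avoids ever making or activating the free (Z)-acid, which is where angelate-type acids isomerise. The Z geometry is stored in alkenyl iodide 14 and must be carried through oxidative addition and CO insertion with retention. The forward reaction must also choose the primary O3–H of 10 over the benzylic O1–H.

**14 ⇒ 13 ⇒ 12 ⇒ 11.** The iodide comes from (E)-but-2-enal 11 by α-iodination, 1,2-reduction and silylation. The methyl/carbonyl trans relationship of 11 becomes the methyl/iodine cis relationship of 12–14, which is exactly the geometry the ester needs.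

**10 ⇒ 9.** C3 is returned to the carboxyl level as an N-acyl oxazolidinone. The forward step is a hydride cleavage that releases the auxiliary 1 and leaves C1 and C2 untouched.

**9 ⇒ 3 + 4 + 5 (key disconnection).** Two bonds at the hub are cut in one operation: C1–C2 (aldol) and C1'–C2' (conjugate addition). This leaves acrylimide 3, aryl alkyne 4 and aryl aldehyde 5, which are one step from or directly articles of commerce. Cutting only C1–C2 would leave a C13 acyl imide that has to be built separately. The forward reaction has to: hydrometalate 4 regioselectively and syn to give the (E)-alkenylborane 6; transfer the alkenyl group 1,4 to 3 to give the Z boron enolate 7; and let 7 add to 5 under auxiliary control to give aldolate 8 and, after work-up, 9.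

**3 ⇒ 1 + 2.** N-Acylation of the commercial (S)-auxiliary 1 with acryloyl chloride 2.

## Alternatives that were turned down

**Alternative 1:** (textbook) Cut C1–C2 only. The forward key step is the boron-mediated syn-aldol of the preformed imide (4S)-4-benzyl-3-[(4E)-5-(3,4-dimethoxyphenyl)pent-4-enoyl]-1,3-oxazolidin-2-one A1 with 5, giving 9. It was turned down on step economy. A1 is not commercial and needs about four steps of its own. Its boron enolate is the same kind of species that the chosen step generates directly from 3 and 4, so the stereocontrol is the same at a higher step count. It is kept as the fallback.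

**Alternative 2:** Cut C1–H. The forward key step is an asymmetric transfer hydrogenation with dynamic kinetic resolution of racemic ethyl 2-(3,4-dimethoxybenzoyl)-5-(3,4-dimethoxyphenyl)pent-4-enoate A2. It would be meant to funnel both C2 epimers into the syn hydroxy ester A3, which is then reduced to 10. It was turned down on mechanism. Outer-sphere hydride delivery from a metal-hydride/N–H catalyst does not chelate the 1,3-dicarbonyl unit. In the polar Felkin–Anh arrangement the ester is perpendicular to the carbonyl plane and hydride arrives past the α-hydrogen. That leads to the 2,3-anti ester A4, the wrong diastereomer. A syn outcome would need an internal hydrogen-bond donor such as an N–H amide in place of the ester, and turning that amide into C3H2–OH costs the steps the convergence saved.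

**Alternative 3:** (hidden symmetry) Cut C2–C3 and C1–O1. The forward key step is a catalytic asymmetric Prins reaction of a C1 aldehyde with one of the two equivalent styrene units of (1E,4E)-1,5-bis(3,4-dimethoxyphenyl)penta-1,4-diene A5, giving a 4,5-disubstituted 1,3-dioxane. It was turned down on three grounds:
- Suprafacial addition across an E-alkene gives the trans-dioxane A6, and so does the stepwise route through the well-stabilised 3,4-dimethoxybenzyl cation; the target needs the cis (syn) relationship.
- Two identical alkenes give statistical mono/bis functionalisation.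
- The doubly allylic CH2 of A5 invites acid-induced isomerisation to the conjugated diene.

Key step: step 2

Assumption: commercial crotonaldehyde is used as its (E)-isomer 11, and 9-BBN-H in step 2 is counted as a reagent because none of its non-hydrogen atoms reach 9.

## Route

Step 1
Reactants: 1 (4S)-4-benzyl-1,3-oxazolidin-2-one; 2 acryloyl chloride
Product: 3 (4S)-3-acryloyl-4-benzyl-1,3-oxazolidin-2-one
Conditions: MeMgBr (1.05 equiv), THF, 0 °C; then 2, −78 → 0 °C
Reagents that add atoms: none
Why: N-acylation of the bromomagnesium salt of the oxazolidinone; the magnesium amide is mild enough to avoid anionic polymerisation of the acrylimide, and no stereocentre is formed or touched.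

Step 2
Reactants: 4 4-ethynyl-1,2-dimethoxybenzene; 3 (4S)-3-acryloyl-4-benzyl-1,3-oxazolidin-2-one; 5 3,4-dimethoxybenzaldehyde
Product: 9 (4S)-4-benzyl-3-{(2S,4E)-5-(3,4-dimethoxyphenyl)-2-[(S)-(3,4-dimethoxyphenyl)(hydroxy)methyl]pent-4-enoyl}-1,3-oxazolidin-2-one, via the (E)-alkenyl-9-BBN 6 (not isolated), via the Z boron enolate 7 (not isolated), via the boron aldolate 8 (not isolated)
Conditions: 4 (1.3 equiv), 9-BBN-H (1.2 equiv), THF, 0 → 25 °C; then 3 (1.0 equiv), [Rh(OH)(cod)]2 (2.5 mol %), toluene, 25–40 °C; then 5 (1.3 equiv), −78 → 0 °C; then pH 7 buffer, MeOH, 30 % H2O2, 0 °C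
Reagents that add atoms: none
Why: Proposed new method: syn-hydroboration of the terminal alkyne 4 puts boron on the terminal carbon and gives the (E)-alkenylborane 6; transmetalation to Rh(I), 1,4-insertion of the s-cis acrylimide 3 and boron-for-rhodium exchange at the oxa-π-allyl stage should deliver the 9-BBN enolate 7 and a new alkenyl–Rh. The closest known reaction type is the Rh-catalysed 1,4-addition of B-aryl-9-BBN reagents to enones, which gives boron enolates that undergo aldol addition, merged here with the Evans boron aldol of N-acyl oxazolidinones; the uncatalysed six-centre 1,4-transfer known for B-alkenyl-9-BBN and s-cis enones would feed the same enolate. No ring is closed; the bonds formed are C1'–C2' (conjugate addition) and C1–C2 (aldol). The enolate is expected as the Z(O) isomer because the E isomer suffers A(1,3) strain against the oxazolidinone, so 7 is the same kind of species that soft enolisation of an N-acyl oxazolidinone gives. Aldehyde 5 displaces the imide carbonyl from boron and reacts through a closed Zimmerman–Traxler chair: the Z enolate fixes the syn C1/C2 relationship, and the benzyl group of the (S)-auxiliary in the dipole-opposed rotamer blocks one enolate face, fixing C2 as S and C1 as S in 9. The step needs 1,4-selectivity and mono-addition (secured by the unhindered β-carbon of 3, the low catalyst loading and the slight excess of 6), a boron and not a rhodium enolate in the aldol event (secured by adding 5 only after 3 is consumed and at −78 °C), and an intact (E)-styrene (hydroboration is stereospecific and nothing later touches it). Oxidative work-up cleaves the B–O bond of aldolate 8.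

Step 3
Reactants: 9 (4S)-4-benzyl-3-{(2S,4E)-5-(3,4-dimethoxyphenyl)-2-[(S)-(3,4-dimethoxyphenyl)(hydroxy)methyl]pent-4-enoyl}-1,3-oxazolidin-2-one
Product: 10 (1S,2R)-1-(3,4-dimethoxyphenyl)-2-[(2E)-3-(3,4-dimethoxyphenyl)prop-2-en-1-yl]propane-1,3-diol
Conditions: LiBH4, MeOH (1 equiv), THF, 0 °C
Reagents that add atoms: none
Why: Reductive cleavage of the N-acyl oxazolidinone at the exocyclic carbonyl by LiBH4 gives the primary alcohol and returns auxiliary 1; no enolisation occurs, and C2 changes from S to R only because C3 drops in CIP priority.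

Step 4
Reactants: 11 (E)-but-2-enal
Product: 12 (Z)-2-iodobut-2-enal
Conditions: I2, K2CO3, DMAP (cat.), THF/H2O (1:1), rt, dark
Reagents that add atoms: iodine, II
Why: α-Iodination of an enal by a Baylis–Hillman-type sequence (conjugate addition of DMAP, iodination of the enolate, elimination); the methyl group stays trans to the formyl group, so iodine ends cis to methyl (Z).

Step 5
Reactants: 12 (Z)-2-iodobut-2-enal
Product: 13 (Z)-2-iodobut-2-en-1-ol
Conditions: NaBH4, MeOH, 0 °C
Reagents that add atoms: none
Why: 1,2-Reduction of the aldehyde by borohydride; the C–I bond and the alkene geometry are not affected at 0 °C.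

Step 6
Reactants: 13 (Z)-2-iodobut-2-en-1-ol
Product: 14 tert-butyl{[(2Z)-2-iodobut-2-en-1-yl]oxy}dimethylsilane
Conditions: TBSCl, imidazole, CH2Cl2, 0 °C → rt
Reagents that add atoms: tert-butyldimethylsilyl chloride, CC(C)(C)[Si](C)(C)Cl
Why: Standard silylation of a primary allylic alcohol; the silyl ether keeps this hydroxyl from competing as a nucleophile in step 7.

Step 7
Reactants: 10 (1S,2R)-1-(3,4-dimethoxyphenyl)-2-[(2E)-3-(3,4-dimethoxyphenyl)prop-2-en-1-yl]propane-1,3-diol; 14 tert-butyl{[(2Z)-2-iodobut-2-en-1-yl]oxy}dimethylsilane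
Product: 15 [(2R,4E)-5-(3,4-dimethoxyphenyl)-2-[(S)-(3,4-dimethoxyphenyl)(hydroxy)methyl]pent-4-en-1-yl] (2Z)-2-{[(tert-butyldimethylsilyl)oxy]methyl}but-2-enoate
Conditions: 14 (1.5 equiv), CO (1 atm), Pd(OAc)2 (5 mol %), Xantphos (6 mol %), i-Pr2NEt, toluene, 60 °C
Reagents that add atoms: carbon monoxide, [C-]#[O+]
Why: Pd-catalysed alkoxycarbonylation of an alkenyl iodide: oxidative addition and CO insertion retain the alkene geometry, so methyl C4'' ends cis to the new ester carbonyl, and the acyl–Pd is captured by the less hindered primary O3–H rather than the benzylic O1–H. No free activated acid and no nucleophilic acyl-transfer catalyst is present, which removes the usual path of Z→E isomerisation.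

Step 8
Reactants: 15 [(2R,4E)-5-(3,4-dimethoxyphenyl)-2-[(S)-(3,4-dimethoxyphenyl)(hydroxy)methyl]pent-4-en-1-yl] (2Z)-2-{[(tert-butyldimethylsilyl)oxy]methyl}but-2-enoate
Product: 16 [(2R,4E)-5-(3,4-dimethoxyphenyl)-2-[(S)-(3,4-dimethoxyphenyl)(hydroxy)methyl]pent-4-en-1-yl] (2Z)-2-(hydroxymethyl)but-2-enoate
Conditions: HF·pyridine, pyridine, THF, 0 °C → rt
Reagents that add atoms: none
Why: Fluoride cleavage of a primary silyl ether under buffered, weakly acidic conditions; the medium is not basic enough for O3→O1 acyl migration and not acidic enough to ionise the benzylic alcohol, and it does not touch either alkene.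

## Compound list

1 | (4S)-4-benzyl-1,3-oxazolidin-2-one | O=C1N[C@@H](Cc2ccccc2)CO1 | starting material
2 | acryloyl chloride | C=CC(Cl)=O | starting material
3 | (4S)-3-acryloyl-4-benzyl-1,3-oxazolidin-2-one | C=CC(=O)N1[C@@H](Cc2ccccc2)COC1=O | intermediate
4 | 4-ethynyl-1,2-dimethoxybenzene | C#Cc1ccc(OC)c(OC)c1 | starting material
5 | 3,4-dimethoxybenzaldehyde | O=Cc1ccc(OC)c(OC)c1 | starting material
6 | 9-[(E)-2-(3,4-dimethoxyphenyl)ethenyl]-9-borabicyclo[3.3.1]nonane (not isolated) | COc1ccc(/C=C/B2C3CCCC2CCC3)cc1OC | intermediate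
7 | (4S)-4-benzyl-3-[(1Z,4E)-1-(9-borabicyclo[3.3.1]nonan-9-yloxy)-5-(3,4-dimethoxyphenyl)penta-1,4-dien-1-yl]-1,3-oxazolidin-2-one (not isolated) | COc1ccc(/C=C/C/C=C(\OB2C3CCCC2CCC3)N2[C@@H](Cc3ccccc3)COC2=O)cc1OC | intermediate
8 | (4S)-4-benzyl-3-{(2S,4E)-2-[(S)-(9-borabicyclo[3.3.1]nonan-9-yloxy)(3,4-dimethoxyphenyl)methyl]-5-(3,4-dimethoxyphenyl)pent-4-enoyl}-1,3-oxazolidin-2-one (not isolated) | O=C(N1[C@@H](Cc2ccccc2)COC1=O)[C@@H](C/C=C/c3ccc(OC)c(OC)c3)[C@H](OB4C5CCCC4CCC5)c6ccc(OC)c(OC)c6 | intermediate
9 | (4S)-4-benzyl-3-{(2S,4E)-5-(3,4-dimethoxyphenyl)-2-[(S)-(3,4-dimethoxyphenyl)(hydroxy)methyl]pent-4-enoyl}-1,3-oxazolidin-2-one | O=C(N1[C@@H](Cc2ccccc2)COC1=O)[C@@H](C/C=C/c3ccc(OC)c(OC)c3)[C@H](O)c4ccc(OC)c(OC)c4 | intermediate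
10 | (1S,2R)-1-(3,4-dimethoxyphenyl)-2-[(2E)-3-(3,4-dimethoxyphenyl)prop-2-en-1-yl]propane-1,3-diol | OC[C@@H](C/C=C/c1ccc(OC)c(OC)c1)[C@H](O)c2ccc(OC)c(OC)c2 | intermediate
11 | (E)-but-2-enal | C/C=C/C=O | starting material
12 | (Z)-2-iodobut-2-enal | C/C=C(\I)C=O | intermediate
13 | (Z)-2-iodobut-2-en-1-ol | C/C=C(\I)CO | intermediate
14 | tert-butyl{[(2Z)-2-iodobut-2-en-1-yl]oxy}dimethylsilane | C/C=C(\I)CO[Si](C)(C)C(C)(C)C | intermediate
15 | [(2R,4E)-5-(3,4-dimethoxyphenyl)-2-[(S)-(3,4-dimethoxyphenyl)(hydroxy)methyl]pent-4-en-1-yl] (2Z)-2-{[(tert-butyldimethylsilyl)oxy]methyl}but-2-enoate | C/C=C(/CO[Si](C)(C)C(C)(C)C)C(=O)OC[C@@H](C/C=C/c1ccc(OC)c(OC)c1)[C@H](O)c2ccc(OC)c(OC)c2 | intermediate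
16 | [(2R,4E)-5-(3,4-dimethoxyphenyl)-2-[(S)-(3,4-dimethoxyphenyl)(hydroxy)methyl]pent-4-en-1-yl] (2Z)-2-(hydroxymethyl)but-2-enoate | C/C=C(/CO)C(=O)OC[C@@H](C/C=C/c1ccc(OC)c(OC)c1)[C@H](O)c1ccc(OC)c(OC)c1 | target

## Step count and least certain steps

Total step count: 8. Longest linear sequence: 5 steps (1, 2, 3, 7, 8; the branch 4, 5, 6, 7, 8 is equally long).

**Step 2 (key step, proposed new method).** Three things are most likely to go wrong:
- The catalytic cycle may stall if the rhodium enolate stays chelated to the imide and exchanges slowly with boron, in which case repeated insertion of 3 (oligomerisation) would compete.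
- Facial or syn selectivity may erode if part of the aldol event runs through a rhodium enolate or an E/Z enolate mixture.
- Double hydroboration of 4 may lower the titre of 6.

Fallback (known chemistry only), setting out from 5 and rejoining at 9: addition of vinylmagnesium bromide to 5 would give racemic 1-(3,4-dimethoxyphenyl)prop-2-en-1-ol F1. A Johnson–Claisen rearrangement (triethyl orthoacetate, cat. propanoic acid, 140 °C) would give ethyl (4E)-5-(3,4-dimethoxyphenyl)pent-4-enoate F2, and saponification (LiOH, THF/H2O) would give (4E)-5-(3,4-dimethoxyphenyl)pent-4-enoic acid F3. Acylation of 1 through the pivaloyl mixed anhydride (PivCl, Et3N, LiCl, THF) would give (4S)-4-benzyl-3-[(4E)-5-(3,4-dimethoxyphenyl)pent-4-enoyl]-1,3-oxazolidin-2-one F4. Soft enolisation of F4 (Bu2BOTf, i-Pr2NEt, CH2Cl2, −78 → 0 °C) followed by 5 would give 9.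

**Step 7.** With only one equivalent of a β-branched primary alcohol, alcoholysis of the acyl–palladium may be slow. Reduction of the acyl–palladium, insertion of the styrene (Heck-type), or partial acylation at O1 could then compete. Fallback, setting out from 14 and rejoining at 15: iodine–lithium exchange (t-BuLi, Et2O, −78 °C) and carboxylation with CO2 would give (2Z)-2-{[(tert-butyldimethylsilyl)oxy]methyl}but-2-enoic acid F5 with retention of geometry. A Mitsunobu esterification of 10 with F5 (PPh3, DIAD, THF, 0 °C) activates the primary alcohol rather than the acid, so it offers no path to Z→E isomerisation, and would give 15.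

**Step 8.** Acyl migration from O3 to O1, ionisation of the electron-rich benzylic alcohol, or Z→E isomerisation by reversible conjugate addition of fluoride or pyridine could accompany desilylation. Fallback, setting out from 13 and rejoining at 16: silylation with chlorotriethylsilane would give triethyl{[(2Z)-2-iodobut-2-en-1-yl]oxy}silane F6. The carbonylative esterification of step 7 with 10 would give [(2R,4E)-5-(3,4-dimethoxyphenyl)-2-[(S)-(3,4-dimethoxyphenyl)(hydroxy)methyl]pent-4-en-1-yl] (2Z)-2-{[(triethylsilyl)oxy]methyl}but-2-enoate F7. The triethylsilyl ether would be cleaved during work-up (dilute aqueous citric acid, THF, 0 °C) to give 16 without a separate fluoride step.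

**Step 1.** Polymerisation of the acrylimide during acylation or isolation. Fallback, setting out from 1 and rejoining at 3: N-acylation (n-BuLi, THF, −78 °C) with 3-bromopropanoyl chloride would give (4S)-4-benzyl-3-(3-bromopropanoyl)-1,3-oxazolidin-2-one F8, and elimination (Et3N, CH2Cl2, 0 °C) immediately before use would give 3.

## Further compounds

F1 | step 2 | 1-(3,4-dimethoxyphenyl)prop-2-en-1-ol (racemic) | C=CC(O)c1ccc(OC)c(OC)c1
F2 | step 2 | ethyl (4E)-5-(3,4-dimethoxyphenyl)pent-4-enoate | CCOC(=O)CC/C=C/c1ccc(OC)c(OC)c1
F3 | step 2 | (4E)-5-(3,4-dimethoxyphenyl)pent-4-enoic acid | OC(=O)CC/C=C/c1ccc(OC)c(OC)c1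
F4 | step 2 | (4S)-4-benzyl-3-[(4E)-5-(3,4-dimethoxyphenyl)pent-4-enoyl]-1,3-oxazolidin-2-one | O=C(CC/C=C/c1ccc(OC)c(OC)c1)N1[C@@H](Cc2ccccc2)COC1=O
F5 | step 7 | (2Z)-2-{[(tert-butyldimethylsilyl)oxy]methyl}but-2-enoic acid | C/C=C(/CO[Si](C)(C)C(C)(C)C)C(O)=O
F6 | step 8 | triethyl{[(2Z)-2-iodobut-2-en-1-yl]oxy}silane | C/C=C(\I)CO[Si](CC)(CC)CC
F7 | step 8 | [(2R,4E)-5-(3,4-dimethoxyphenyl)-2-[(S)-(3,4-dimethoxyphenyl)(hydroxy)methyl]pent-4-en-1-yl] (2Z)-2-{[(triethylsilyl)oxy]methyl}but-2-enoate | C/C=C(/CO[Si](CC)(CC)CC)C(=O)OC[C@@H](C/C=C/c1ccc(OC)c(OC)c1)[C@H](O)c2ccc(OC)c(OC)c2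
F8 | step 1 | (4S)-4-benzyl-3-(3-bromopropanoyl)-1,3-oxazolidin-2-one | O=C(CCBr)N1[C@@H](Cc2ccccc2)COC1=O
A1 | alternative 1 | (4S)-4-benzyl-3-[(4E)-5-(3,4-dimethoxyphenyl)pent-4-enoyl]-1,3-oxazolidin-2-one | O=C(CC/C=C/c1ccc(OC)c(OC)c1)N1[C@@H](Cc2ccccc2)COC1=O
A2 | alternative 2 | ethyl (4E)-2-(3,4-dimethoxybenzoyl)-5-(3,4-dimethoxyphenyl)pent-4-enoate (racemic) | CCOC(=O)C(C/C=C/c1ccc(OC)c(OC)c1)C(=O)c2ccc(OC)c(OC)c2
A3 | alternative 2 | ethyl (2S,4E)-5-(3,4-dimethoxyphenyl)-2-[(S)-(3,4-dimethoxyphenyl)(hydroxy)methyl]pent-4-enoate | CCOC(=O)[C@@H](C/C=C/c1ccc(OC)c(OC)c1)[C@H](O)c2ccc(OC)c(OC)c2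
A4 | alternative 2 | ethyl (2R,4E)-5-(3,4-dimethoxyphenyl)-2-[(S)-(3,4-dimethoxyphenyl)(hydroxy)methyl]pent-4-enoate | CCOC(=O)[C@H](C/C=C/c1ccc(OC)c(OC)c1)[C@H](O)c2ccc(OC)c(OC)c2
A5 | alternative 3 | (1E,4E)-1,5-bis(3,4-dimethoxyphenyl)penta-1,4-diene | COc1ccc(/C=C/C/C=C/c2ccc(OC)c(OC)c2)cc1OC
A6 | alternative 3 | (4S,5S)-4-(3,4-dimethoxyphenyl)-5-[(2E)-3-(3,4-dimethoxyphenyl)prop-2-en-1-yl]-1,3-dioxane (trans; one enantiomer shown) | O1C[C@H](C/C=C/c2ccc(OC)c(OC)c2)[C@H](OC1)c3ccc(OC)c(OC)c3
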